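## Analysis of the target

The target is the 3,4-dimethoxybenzoate of an epoxidised daucane diol. It is a trans-fused hydroazulene in which cyclopentane ring A (C1–C5) and cycloheptane ring B (C5–C10 and C1) share the C1–C5 bond; daucane numbering is used throughout and β means the face of the C1 methyl. C1 is quaternary (angular methyl), C4 carries a tertiary hydroxyl and the isopropyl group, C5 is the ring-fusion CH, C6 bears the ester, and C8 (methyl) and C9 form a trisubstituted epoxide. There are six stereocentres, C1 (R), C4 (R), C5 (S), C6 (S), C8 (R) and C9 (S): the 4-hydroxyl is β, H-5 is α, the C6 oxygen and the epoxide oxygen are α, so C1, C5, C4 and C6 are contiguous and the oxygens at C4 and C6 are 1,3-anti. The sensitive groups are the epoxide (a C4 hydroxyl on the opposite face can open it across the ring under acid), the tertiary alcohol β to C6 (dehydration or retro-aldol whenever C6 is a ketone) and the aryl ester. The hard points are the quaternary centre at the ring fusion, a seven-membered ring with an isolated alkene exactly at C8–C9, and the C6 carbinol, whose hydrogen must come from the face of the angular methyl. The strategy rests on one feature: C5 to C10 of ring B carry oxygen at C6 and methyl at C8, the 1,3 pattern of a 2-methoxy-4-methylphenyl ring with C5 as ipso carbon. The seventh atom, C1 with its methyl, can then be inserted between C5 and the free ortho carbon C10 as a carbene carbon tied to C5 through C4–C3–C2, which closes ring A in the same event. Intermediates without the isopropyl group are named as 11,12,13-trinordaucanes.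

## Retrosynthetic reasoning

The ester C–O bond is cut first, 27 to epoxy diol 25 and acid chloride 26. Only the secondary 6-hydroxyl of 25 can be acylated, and putting the ester on last keeps it away from every reducing and organometallic step.

The epoxide is removed next, 25 to diol 24. The free 6α-hydroxyl of 24 is homoallylic to C8=C9 and can deliver the oxygen to the α face, which is why epoxidation precedes acylation.

The C6–H bond is cut, 24 to hydroxy ketone 23. Hydride has to arrive on the β face, under the angular methyl, and a reagent from outside would take the other face. The tertiary 4β-hydroxyl of 23 can carry the hydride to that face internally and give the 1,3-anti diol, so C6 stays at the ketone level until the end.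

The C4–isopropyl bond is cut, 23 through acetal 22 to ketone 20 and Grignard reagent 21. The angular methyl and the C5–C6 bond block the β face of the C4 carbonyl, so the nucleophile enters α and the hydroxyl ends β. C6 must be masked (dioxolane) while C4 is a ketone, otherwise a 1,3-diketone would erase C5.

Functional-group changes lead from 20 back to 15: C4 alcohol 19, silyl ether 18, xanthate 17, alcohol 16, hydroxy ketone 15. The oxygen at C2, a by-product of the ring-forming step, is taken out by radical deoxygenation. This is placed after the triene has been reduced, because a C2 radical beside a vinyl-substituted C1 would rearrange.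

Hydroxy ketone 15 comes from dienedione 14 by dissolving-metal reduction. 1,6-Reduction of the dienone and kinetic protonation put the alkene at C8–C9, and the saturated C2 ketone is reduced in the same pot while C6 is protected as its dienolate. 14 comes from enol ether 13 by hydrolysis, which also creates C5.

The key disconnection cuts C1–C5 and C1–C10 of 13, through norcaradiene 12, back to diazoketone 11. Both rings, the quaternary centre, the C6 oxygen and the C8 methyl then come from one aromatic precursor. An acetal would be the plain mask for the C4 ketone, but its oxygen sits five atoms from the carbene carbon and would form an oxonium ylide followed by a Stevens shift. C4 is therefore carried as a hindered silyl ether. The stereocentre this creates is used: it steers the arene face in the key step and later holds the ring fusion trans.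

Diazoketone 11 is cut at the acyl–diazo carbon bond into acid 7 and diazoethane 10 (from 8). This brings the methyl and the diazo carbon together, so no regiochemical question arises. Acid 7 goes back through silyl ether 6 and carbinol 5 (asymmetric transfer hydrogenation) to keto ester 4, and 4 is a Claisen product of ketone 2 and carbonate 3; 2 is the methyl ether of 1.

## Alternatives that were turned down

Alternative 1: Ring A is cut at C1–C5 and seen as the contraction product of a six-membered ring; ring B is left for a later annulation.
- Forward key step: a terpene-derived cyclohexane with a silyloxy group at C6 and an epoxide across C4–C5 is treated with the bulky Lewis acid MeAl(OAr)2 A1 (Ar = 4-bromo-2,6-di-tert-butylphenyl). C1 shifts from C6 to C5 as the epoxide opens and the cyclopentane aldehyde A2 results.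
- For it: the start is from the chiral pool, the anti shift is stereospecific, and A2 already holds C1, C4 (with isopropyl and protected oxygen) and C5, with an aldehyde at C6 and an allyl group for ring B. There is no surplus oxygen at C2, so on oxidation-state economy it is stronger than the chosen route.
- Against it: the shift needs positive charge at secondary C5, while the neighbouring epoxide carbon C4 is tertiary and will ionise first, which favours hydride shift or elimination. The migrating group is a quaternary ring carbon and needs one exact relative configuration at four centres of the precursor. A2 is an epimerisable β-silyloxy aldehyde, and C6 would then have to be set by an addition under acyclic control before a metathesis closes ring B.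
- Comparison: the chosen strategy makes both rings and C1 in one catalytic step and sets C6 at the end by internal hydride delivery. It pays for this with three steps at C2 and a longer redox sequence.

Alternative 2: The C1–CH3 and C5–C6 bonds are cut, which leads back to cyclopentenone A3.
- Forward key step: Me3Al A4 with Cu(OTf)2 A5 and a chiral N-heterocyclic carbene ligand transfers methyl to C1, and the aluminium enolate is trapped at C5 by acrolein A6 to give aldol A7.
- For it: it is the shortest entry to ring A, the quaternary centre is made by a precedented catalytic method, the C4 carbonyl is in place for the isopropyl addition, and no oxygen has to be removed. Up to this point it is clearly shorter than the chosen route.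
- Against it: five-membered enones are the weakest substrates for this addition, aluminium enolates are sluggish aldol donors, and A6 can react at either end or polymerise. The C6 carbinol centre is not controlled, and A7 is a β-hydroxy ketone open to retro-aldol and dehydration. Ring-closing metathesis of A7 would put the alkene at C7–C8, allylic to the C6 oxygen, and moving it to C8–C9 has no driving force.
- Comparison: the chosen strategy takes the C8 methyl and the 8,9 position of the alkene from the arene pattern and the dienone reduction, and C6 from a directed reduction.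

Alternative 3: Ring B is cut at C6–C7 and C1–C10, leaving ring A as the cyclopentenyl diazoacetate A8 and C7–C10 as isoprene A9.
- Forward key step: Rh2(DOSP)4 A10, used as whichever enantiomer delivers A11, forms the vinylcarbenoid, which cyclopropanates the methyl-bearing alkene of A9; Cope rearrangement of the cis-divinylcyclopropane gives cycloheptadiene ester A11.
- For it: it is convergent and puts the 8,9-alkene and the C8 methyl in place directly, which is better than the chosen route on that point, and it carries no C2 oxygen.
- Against it: C6 ends with an ester carbon that must be degraded to oxygen. The cyclopropanation must choose the more substituted alkene of A9. The Cope step has to create quaternary C1 from a fully substituted alkene carbon whose methyl points into the boat transition state, the known weak point of this rearrangement. A8 also has a stereocentre next to the carbenoid that may oppose A10.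
- Comparison: in the chosen strategy the quaternary centre is the carbene carbon itself, the reaction is intramolecular, and the C6 oxygen is native to the arene.

Key step: step 7

Assumption: the diphenyl bis(oxazoline) ligand is taken as the enantiomer that favours the same arene face as the C4 stereocentre of 11; a trial shows which this is.

## Route

Step 1
Reactants: 1 2'-hydroxy-4'-methylacetophenone
Product: 2 2'-methoxy-4'-methylacetophenone
Conditions: MeI, K2CO3, acetone, reflux
Reagents that add atoms: iodomethane, CI
Why: Williamson ether synthesis on the only acidic site; capping the phenol also prevents coumarin formation in the next step.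

Step 2
Reactants: 2 2'-methoxy-4'-methylacetophenone; 3 dimethyl carbonate
Product: 4 methyl 3-(2-methoxy-4-methylphenyl)-3-oxopropanoate
Conditions: NaH (2.2 equiv), THF, reflux; then 1 M HCl
Reagents that add atoms: none
Why: Crossed Claisen condensation of the methyl ketone enolate with a carbonate that cannot enolise; formation of the stabilised enolate of 4 drives it to completion.

Step 3
Reactants: 4 methyl 3-(2-methoxy-4-methylphenyl)-3-oxopropanoate
Product: 5 methyl (R)-3-hydroxy-3-(2-methoxy-4-methylphenyl)propanoate
Conditions: RuCl[(R,R)-TsDPEN](p-cymene) (1 mol %), HCO2H/Et3N (5:2), 40 °C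
Reagents that add atoms: none
Why: Noyori asymmetric transfer hydrogenation of an aryl ketone; the (R,R) catalyst should give the (R)-carbinol (aryl ranks above the CH2CO2Me arm), and this centre later selects the arene face in step 7.

Step 4
Reactants: 5 methyl (R)-3-hydroxy-3-(2-methoxy-4-methylphenyl)propanoate
Product: 6 methyl (R)-3-(2-methoxy-4-methylphenyl)-3-(triisopropylsilyloxy)propanoate
Conditions: TIPSOTf, 2,6-lutidine, CH2Cl2, 0 °C
Reagents that add atoms: triisopropylsilyl trifluoromethanesulfonate, CC(C)[Si](OS(=O)(=O)C(F)(F)F)(C(C)C)C(C)C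
Why: Silylation with a silyl triflate; the bulky, weakly basic silyl ether cannot form an oxonium ylide with the carbene of step 7 and should survive the acidic and reducing steps up to step 13.

Step 5
Reactants: 6 methyl (R)-3-(2-methoxy-4-methylphenyl)-3-(triisopropylsilyloxy)propanoate
Product: 7 (R)-3-(2-methoxy-4-methylphenyl)-3-(triisopropylsilyloxy)propanoic acid
Conditions: LiOH, THF/MeOH/H2O, rt; then 1 M HCl to pH 3
Reagents that add atoms: lithium hydroxide, [Li+].[OH-]
Why: Ester saponification; the mild conditions at room temperature should avoid β-elimination of the silyloxy group.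

Step 6
Reactants: 7 (R)-3-(2-methoxy-4-methylphenyl)-3-(triisopropylsilyloxy)propanoic acid; 8 N-ethyl-N-nitrosourea
Product: 11 (R)-2-diazo-5-(2-methoxy-4-methylphenyl)-5-(triisopropylsilyloxy)pentan-3-one, via acid chloride 9 (not isolated), via diazoethane 10 (not isolated)
Conditions: (COCl)2, DMF (cat.), CH2Cl2, 0 °C to rt, evaporate; then 10 (3 equiv, made from 8 with 40 % aq KOH in Et2O at 0 °C), Et2O, −20 to 0 °C
Reagents that add atoms: oxalyl chloride, ClC(=O)C(=O)Cl (supplies the chlorine of 9)
Why: Acylation of a diazoalkane by an acid chloride (the diazoketone synthesis of the Arndt–Eistert sequence); the methyl group and the diazo carbon arrive together, so the position of the diazo group is not in question, and excess diazoethane takes up the HCl.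

Step 7
Reactants: 11 (R)-2-diazo-5-(2-methoxy-4-methylphenyl)-5-(triisopropylsilyloxy)pentan-3-one
Product: 13 (3R,8aR)-4-methoxy-6,8a-dimethyl-3-(triisopropylsilyloxy)-3,8a-dihydroazulen-1(2H)-one (6-methoxy-4α-silyloxy-11,12,13-trinordauca-5,7,9-trien-2-one), via norcaradiene 12 (not isolated)
Conditions: [Cu(MeCN)4]PF6 (5 mol %), 2,2'-(propane-2,2-diyl)bis(4-phenyl-4,5-dihydrooxazole) (6 mol %, enantiomer matched to 11), CH2Cl2, 40 °C, slow addition of 11
Reagents that add atoms: none
Why: Loss of N2 from 11 at monovalent copper gives an electrophilic copper carbene at C1, which adds across the C5–C10 bond of the arene to norcaradiene 12, and disrotatory six-electron opening of that bond gives cycloheptatriene 13 (intramolecular Buchner reaction). The closest known reaction is the enantioselective Buchner cyclisation of 2-diazo-5-arylpentan-3-ones to 8a-methylazulenones with copper bis(oxazoline) catalysts. Ring A closes as a five-membered ring when the tethered carbene carbon bonds to the ipso carbon C5, the cyclopropane being completed at C10; ring B is formed by ring expansion, the benzene ring opening from six to seven atoms around the inserted C1. The new stereocentre C1 is fixed by the arene face that is attacked: C4 keeps its hydrogen next to the ortho methoxy group (allylic 1,3-strain) and its silyloxy group on the face away from the carbene, so the C1 methyl ends trans to the silyloxy group, and the ligand is chosen to favour the same face. Regioselectivity comes from the methoxy group, which blocks its own ortho carbon, so the carbene takes the free C5–C10 bond and methoxy and methyl end at C6 and C8. The arene must win over 1,2-hydride shift of the α-methyl carbene and over attack at oxygen; the ipso carbon, activated by the ortho methoxy and para methyl groups, speeds the first, and the hindered silyl ether in place of an acetal removes the second.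

Step 8
Reactants: 13 (3R,8aR)-4-methoxy-6,8a-dimethyl-3-(triisopropylsilyloxy)-3,8a-dihydroazulen-1(2H)-one
Product: 14 4α-(triisopropylsilyloxy)-11,12,13-trinordauca-7,9-diene-2,6-dione (5αH; trans-fused)
Conditions: 5 % aq oxalic acid, THF, 0 °C to rt
Reagents that add atoms: water, O
Why: Enol ether hydrolysis: protonation at C5 gives an oxocarbenium ion stabilised by the diene, water adds at C6 and methanol leaves. C5 is set here; protonation and any equilibration through the enol should favour the trans-fused epimer (H-5 α), in which C6 lies anti to the bulky 4α-silyloxy group on ring A.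

Step 9
Reactants: 14 4α-(triisopropylsilyloxy)-11,12,13-trinordauca-7,9-diene-2,6-dione
Product: 15 2ξ-hydroxy-4α-(triisopropylsilyloxy)-11,12,13-trinordauc-8-en-6-one
Conditions: Li (6 equiv), t-BuOH (3 equiv), NH3/THF, −78 °C; solid NH4Cl
Reagents that add atoms: none
Why: Dissolving-metal reduction: the linear dienone takes two electrons and a proton at C10 to give the C6 dienolate, which resists further reduction and is protonated at C7 on quench, leaving the alkene at C8–C9. The saturated C2 ketone is reduced to its alkoxide in the same pot, which distinguishes the two carbonyl groups; the configuration at C2 does not matter because the centre is removed in step 12.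

Step 10
Reactants: 15 2ξ-hydroxy-4α-(triisopropylsilyloxy)-11,12,13-trinordauc-8-en-6-one
Product: 16 6,6-(ethylenedioxy)-4α-(triisopropylsilyloxy)-11,12,13-trinordauc-8-en-2ξ-ol
Conditions: ethylene glycol, PPTS (cat.), benzene, reflux, Dean–Stark
Reagents that add atoms: ethylene glycol, OCCO
Why: Acid-catalysed acetalisation with removal of water; in the dioxolane the alkene stays at C8–C9, and the mask later allows C4 to be a ketone without a 1,3-diketone being formed.

Step 11
Reactants: 16 6,6-(ethylenedioxy)-4α-(triisopropylsilyloxy)-11,12,13-trinordauc-8-en-2ξ-ol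
Product: 17 O-[6,6-(ethylenedioxy)-4α-(triisopropylsilyloxy)-11,12,13-trinordauc-8-en-2ξ-yl] S-methyl dithiocarbonate
Conditions: NaH, imidazole (cat.), THF, 0 °C to rt; CS2; MeI
Reagents that add atoms: carbon disulfide, S=C=S; iodomethane, CI
Why: Xanthate formation, the first half of the Barton–McCombie deoxygenation; the C2 hydroxyl is the only free one.

Step 12
Reactants: 17 O-[6,6-(ethylenedioxy)-4α-(triisopropylsilyloxy)-11,12,13-trinordauc-8-en-2ξ-yl] S-methyl dithiocarbonate
Product: 18 6,6-(ethylenedioxy)-4α-(triisopropylsilyloxy)-11,12,13-trinordauc-8-ene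
Conditions: Bu3SnH, AIBN (cat.), toluene, 110 °C
Reagents that add atoms: none
Why: Barton–McCombie radical deoxygenation; the only alkene left is too far from the C2 radical for cyclisation, which is why this step follows the reduction of the triene.

Step 13
Reactants: 18 6,6-(ethylenedioxy)-4α-(triisopropylsilyloxy)-11,12,13-trinordauc-8-ene
Product: 19 6,6-(ethylenedioxy)-11,12,13-trinordauc-8-en-4α-ol
Conditions: TBAF, THF, 50 °C; aq NH4Cl
Reagents that add atoms: none
Why: Fluoride cleavage of the silyl ether; acetal and alkene are inert.

Step 14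
Reactants: 19 6,6-(ethylenedioxy)-11,12,13-trinordauc-8-en-4α-ol
Product: 20 6,6-(ethylenedioxy)-11,12,13-trinordauc-8-en-4-one
Conditions: Dess–Martin periodinane, NaHCO3, CH2Cl2, 0 °C to rt
Reagents that add atoms: none
Why: Dess–Martin oxidation under buffered, non-basic conditions, so that C5, now between a ketone and the acetal carbon, is not epimerised and the β-acetal is not eliminated.

Step 15
Reactants: 20 6,6-(ethylenedioxy)-11,12,13-trinordauc-8-en-4-one; 21 isopropylmagnesium chloride
Product: 22 6,6-(ethylenedioxy)dauc-8-en-4β-ol
Conditions: CeCl3 (anhydrous, 3 equiv), 21 (3 equiv), THF, −78 to −40 °C; aq NH4Cl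
Reagents that add atoms: none
Why: 1,2-Addition of an organocerium reagent made from 21 and CeCl3, which is nucleophilic but hardly basic, so enolisation toward C5 and reduction are held back. The angular methyl and the C5–C6 bond shield the β face of the cyclopentanone, so isopropyl should enter from the α face and the C4 hydroxyl end β (C4 R), as in the target.

Step 16
Reactants: 22 6,6-(ethylenedioxy)dauc-8-en-4β-ol
Product: 23 4β-hydroxydauc-8-en-6-one
Conditions: PPTS (0.2 equiv), acetone/H2O (10:1), 40 °C, stopped at full conversion
Reagents that add atoms: water, O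
Why: Mild acid-catalysed acetal hydrolysis; the weak acid should leave the tertiary alcohol and the β,γ position of the alkene untouched, and the trans ring fusion is kept because C6 lies anti to the α isopropyl group. 23 is used at once.

Step 17
Reactants: 23 4β-hydroxydauc-8-en-6-one
Product: 24 dauc-8-ene-4β,6α-diol (jaeschkeanadiol)
Conditions: Me4NBH(OAc)3 (5 equiv), MeCN/AcOH (1:1), −30 °C
Reagents that add atoms: none
Why: Hydroxyl-directed reduction (Evans–Saksena): the tertiary 4β-hydroxyl exchanges onto boron and delivers hydride internally to the β face of C6, against the steric bias of the angular methyl, which should give the 1,3-anti diol with the 6α-hydroxyl (C6 S).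

Step 18
Reactants: 24 dauc-8-ene-4β,6α-diol
Product: 25 8α,9α-epoxydaucane-4β,6α-diol
Conditions: VO(acac)2 (5 mol %), t-BuOOH (1.5 equiv), CH2Cl2, 0 °C to rt
Reagents that add atoms: tert-butyl hydroperoxide, CC(C)(C)OO
Why: Hydroxyl-directed epoxidation: the homoallylic 6α-hydroxyl binds vanadium and delivers oxygen to the α face of C8=C9, which is also the face free of the angular methyl; this sets C8 (R) and C9 (S).

Step 19
Reactants: 25 8α,9α-epoxydaucane-4β,6α-diol; 26 3,4-dimethoxybenzoyl chloride
Product: 27 (1R,4R,5S,6S,8R,9S)-8,9-epoxy-4-hydroxydaucan-6-yl 3,4-dimethoxybenzoate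
Conditions: Et3N, DMAP, CH2Cl2, 0 °C to rt
Reagents that add atoms: none
Why: DMAP-catalysed acylation; only the secondary 6-hydroxyl should react, the tertiary 4-hydroxyl being too hindered, and the basic medium keeps the epoxide closed.

## Compound list

1 | 2'-hydroxy-4'-methylacetophenone | CC(=O)c1ccc(C)cc1O | starting material
2 | 2'-methoxy-4'-methylacetophenone | COc1cc(C)ccc1C(C)=O | intermediate
3 | dimethyl carbonate | COC(=O)OC | starting material
4 | methyl 3-(2-methoxy-4-methylphenyl)-3-oxopropanoate | COC(=O)CC(=O)c1ccc(C)cc1OC | intermediate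
5 | methyl (R)-3-hydroxy-3-(2-methoxy-4-methylphenyl)propanoate | COc1cc(C)ccc1[C@H](O)CC(=O)OC | intermediate
6 | methyl (R)-3-(2-methoxy-4-methylphenyl)-3-(triisopropylsilyloxy)propanoate | COc1cc(C)ccc1[C@H](O[Si](C(C)C)(C(C)C)C(C)C)CC(=O)OC | intermediate
7 | (R)-3-(2-methoxy-4-methylphenyl)-3-(triisopropylsilyloxy)propanoic acid | COc1cc(C)ccc1[C@H](O[Si](C(C)C)(C(C)C)C(C)C)CC(=O)O | intermediate
8 | N-ethyl-N-nitrosourea | CCN(N=O)C(N)=O | starting material
9 | (R)-3-(2-methoxy-4-methylphenyl)-3-(triisopropylsilyloxy)propanoyl chloride | COc1cc(C)ccc1[C@H](O[Si](C(C)C)(C(C)C)C(C)C)CC(=O)Cl | intermediate (not isolated)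
10 | diazoethane | CC=[N+]=[N-] | intermediate (not isolated)
11 | (R)-2-diazo-5-(2-methoxy-4-methylphenyl)-5-(triisopropylsilyloxy)pentan-3-one | COc1cc(C)ccc1[C@H](O[Si](C(C)C)(C(C)C)C(C)C)CC(=O)C(C)=[N+]=[N-] | intermediate
12 | norcaradiene valence isomer of 13 (cyclopropane C1–C5–C10, diene C6=C7–C8=C9) | COC1=CC(C)=C[C@@H]2[C@@]3(C)C(=O)C[C@@H](O[Si](C(C)C)(C(C)C)C(C)C)[C@@]123 | intermediate (not isolated)
13 | (3R,8aR)-4-methoxy-6,8a-dimethyl-3-(triisopropylsilyloxy)-3,8a-dihydroazulen-1(2H)-one | COC1=C2[C@H](O[Si](C(C)C)(C(C)C)C(C)C)CC(=O)[C@]2(C)C=CC(C)=C1 | intermediate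
14 | 4α-(triisopropylsilyloxy)-11,12,13-trinordauca-7,9-diene-2,6-dione (5αH) | O=C1C=C(C)C=C[C@@]2(C)C(=O)C[C@@H](O[Si](C(C)C)(C(C)C)C(C)C)[C@H]12 | intermediate
15 | 2ξ-hydroxy-4α-(triisopropylsilyloxy)-11,12,13-trinordauc-8-en-6-one (C2 not defined) | O=C1CC(C)=CC[C@@]2(C)C(O)C[C@@H](O[Si](C(C)C)(C(C)C)C(C)C)[C@H]12 | intermediate
16 | 6,6-(ethylenedioxy)-4α-(triisopropylsilyloxy)-11,12,13-trinordauc-8-en-2ξ-ol | O1CCOC12CC(C)=CC[C@@]3(C)C(O)C[C@@H](O[Si](C(C)C)(C(C)C)C(C)C)[C@H]23 | intermediate
17 | O-[6,6-(ethylenedioxy)-4α-(triisopropylsilyloxy)-11,12,13-trinordauc-8-en-2ξ-yl] S-methyl dithiocarbonate | O1CCOC12CC(C)=CC[C@@]3(C)C(OC(=S)SC)C[C@@H](O[Si](C(C)C)(C(C)C)C(C)C)[C@H]23 | intermediate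
18 | 6,6-(ethylenedioxy)-4α-(triisopropylsilyloxy)-11,12,13-trinordauc-8-ene | O1CCOC12CC(C)=CC[C@@]3(C)CC[C@@H](O[Si](C(C)C)(C(C)C)C(C)C)[C@H]23 | intermediate
19 | 6,6-(ethylenedioxy)-11,12,13-trinordauc-8-en-4α-ol | O1CCOC12CC(C)=CC[C@@]3(C)CC[C@@H](O)[C@H]23 | intermediate
20 | 6,6-(ethylenedioxy)-11,12,13-trinordauc-8-en-4-one | O1CCOC12CC(C)=CC[C@@]3(C)CCC(=O)[C@H]23 | intermediate
21 | isopropylmagnesium chloride | CC(C)[Mg]Cl | starting material
22 | 6,6-(ethylenedioxy)dauc-8-en-4β-ol | O1CCOC12CC(C)=CC[C@@]3(C)CC[C@@](O)(C(C)C)[C@H]23 | intermediate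
23 | 4β-hydroxydauc-8-en-6-one | O=C1CC(C)=CC[C@@]2(C)CC[C@@](O)(C(C)C)[C@H]12 | intermediate
24 | dauc-8-ene-4β,6α-diol (jaeschkeanadiol) | O[C@H]1CC(C)=CC[C@@]2(C)CC[C@@](O)(C(C)C)[C@H]12 | intermediate
25 | 8α,9α-epoxydaucane-4β,6α-diol | O[C@H]1C[C@@]2(C)O[C@H]2C[C@@]2(C)CC[C@@](O)(C(C)C)[C@H]12 | intermediate
26 | 3,4-dimethoxybenzoyl chloride | COc1ccc(cc1OC)C(=O)Cl | starting material
27 | (1R,4R,5S,6S,8R,9S)-8,9-epoxy-4-hydroxydaucan-6-yl 3,4-dimethoxybenzoate | COc1ccc(C(=O)O[C@H]2C[C@@]3(C)O[C@H]3C[C@@]3(C)CC[C@@](O)(C(C)C)[C@H]23)cc1OC | target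

## Step count and least certain steps

Total: 19 steps. Longest linear sequence: 19 steps (1 to 27); diazoethane 10 is generated inside step 6.

**Step 7 (key step).** The α-methyl carbene may undergo 1,2-hydride shift to an enone before it reaches the arene. The fallback takes the methyl group off the carbene. It sets out from acid 7: its acid chloride 9 is treated with trimethylsilyldiazomethane and Et3N to give (R)-1-diazo-4-(2-methoxy-4-methylphenyl)-4-(triisopropylsilyloxy)butan-2-one F1. The Buchner reaction of F1 with Rh2(OAc)4 in CH2Cl2, where no hydride shift is possible and C4 alone chooses the face, gives 6-methoxy-4α-(triisopropylsilyloxy)-11,12,13,15-tetranordauca-5,7,9-trien-2-one F2. Deprotonation at the doubly allylic C1 with LiN(iPr)2 at −78 °C and α-methylation with MeI anti to the 4α-silyloxy group returns to 13.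

**Step 9.** Enolisation of the C2 ketone may compete with its reduction, leaving ketone behind and letting the C2 enolate expel the β-silyloxy group; the freed C6 ketone may also be over-reduced on quench. The fallback sets out from 13: NaBH4 in MeOH reduces its only ketone to 6-methoxy-4α-(triisopropylsilyloxy)-11,12,13-trinordauca-5,7,9-trien-2ξ-ol F3. Oxalic acid hydrolysis gives 2ξ-hydroxy-4α-(triisopropylsilyloxy)-11,12,13-trinordauca-7,9-dien-6-one F4, and Li (2.5 equiv) in NH3 without alcohol then reduces only the dienone and returns to 15.

**Step 15.** The secondary Grignard reagent may transfer hydride (reduction of C4) or enolise toward C5 with opening of the acetal, because the carbonyl sits in a crowded position. The fallback sets out from 20: isopropenylmagnesium bromide with CeCl3, a smaller sp2 nucleophile with no hydride to transfer, gives 6,6-(ethylenedioxy)dauca-8,11-dien-4β-ol F5. Hydrogenation with RhCl(PPh3)3 and H2 saturates only the 1,1-disubstituted alkene and returns to 22.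

**Step 16.** Under acid the freed ketone may enolise toward C7 and the alkene may move into conjugation (C7=C8), or the tertiary aldol may dehydrate. The fallback unveils C6 by oxidation instead of hydrolysis and sets out from 15:
- 1,1'-thiocarbonyldiimidazole gives the O-(6-oxo-4α-(triisopropylsilyloxy)-11,12,13-trinordauc-8-en-2ξ-yl) imidazole-1-carbothioate F6.
- Bu3SnH/AIBN gives 4α-(triisopropylsilyloxy)-11,12,13-trinordauc-8-en-6-one F7.
- NaBH4 gives 4α-(triisopropylsilyloxy)-11,12,13-trinordauc-8-en-6ξ-ol F8.
- NaH and 4-methoxybenzyl chloride give the 6-(4-methoxybenzyl) ether F9.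
- TBAF gives 6ξ-(4-methoxybenzyloxy)-11,12,13-trinordauc-8-en-4α-ol F10.
- Dess–Martin periodinane gives 6ξ-(4-methoxybenzyloxy)-11,12,13-trinordauc-8-en-4-one F11.
- 21 with CeCl3 gives 6ξ-(4-methoxybenzyloxy)dauc-8-en-4β-ol F12.
- DDQ gives dauc-8-ene-4β,6ξ-diol F13.
- Buffered Dess–Martin oxidation of the secondary hydroxyl returns to 23 under neutral conditions.

**Step 18.** The Lewis-acidic vanadium may let the 4β-hydroxyl open the new epoxide across the ring, or oxygen delivery may be slow for a homoallylic alcohol. The fallback sets out from 24: acylation with 26 and DMAP gives 4β-hydroxydauc-8-en-6α-yl 3,4-dimethoxybenzoate F14. Epoxidation with mCPBA and NaHCO3, controlled only by the angular methyl shielding the β face, returns to 27.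

## Further compounds

F1 | step 7 | (R)-1-diazo-4-(2-methoxy-4-methylphenyl)-4-(triisopropylsilyloxy)butan-2-one | COc1cc(C)ccc1[C@H](O[Si](C(C)C)(C(C)C)C(C)C)CC(=O)C=[N+]=[N-]
F2 | step 7 | 6-methoxy-4α-(triisopropylsilyloxy)-11,12,13,15-tetranordauca-5,7,9-trien-2-one | COC1=C2[C@H](O[Si](C(C)C)(C(C)C)C(C)C)CC(=O)C2C=CC(C)=C1
F3 | step 9 | 6-methoxy-4α-(triisopropylsilyloxy)-11,12,13-trinordauca-5,7,9-trien-2ξ-ol | COC1=C2[C@H](O[Si](C(C)C)(C(C)C)C(C)C)CC(O)[C@]2(C)C=CC(C)=C1
F4 | step 9 | 2ξ-hydroxy-4α-(triisopropylsilyloxy)-11,12,13-trinordauca-7,9-dien-6-one | O=C1C=C(C)C=C[C@@]2(C)C(O)C[C@@H](O[Si](C(C)C)(C(C)C)C(C)C)[C@H]12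
F5 | step 15 | 6,6-(ethylenedioxy)dauca-8,11-dien-4β-ol | O1CCOC12CC(C)=CC[C@@]3(C)CC[C@@](O)(C(C)=C)[C@H]23
F6 | step 16 | O-(6-oxo-4α-(triisopropylsilyloxy)-11,12,13-trinordauc-8-en-2ξ-yl) 1H-imidazole-1-carbothioate | O=C1CC(C)=CC[C@@]2(C)C(OC(=S)n3ccnc3)C[C@@H](O[Si](C(C)C)(C(C)C)C(C)C)[C@H]12
F7 | step 16 | 4α-(triisopropylsilyloxy)-11,12,13-trinordauc-8-en-6-one | O=C1CC(C)=CC[C@@]2(C)CC[C@@H](O[Si](C(C)C)(C(C)C)C(C)C)[C@H]12
F8 | step 16 | 4α-(triisopropylsilyloxy)-11,12,13-trinordauc-8-en-6ξ-ol | OC1CC(C)=CC[C@@]2(C)CC[C@@H](O[Si](C(C)C)(C(C)C)C(C)C)[C@H]12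
F9 | step 16 | 6ξ-(4-methoxybenzyloxy)-4α-(triisopropylsilyloxy)-11,12,13-trinordauc-8-ene | COc1ccc(COC2CC(C)=CC[C@@]3(C)CC[C@@H](O[Si](C(C)C)(C(C)C)C(C)C)[C@H]23)cc1
F10 | step 16 | 6ξ-(4-methoxybenzyloxy)-11,12,13-trinordauc-8-en-4α-ol | COc1ccc(COC2CC(C)=CC[C@@]3(C)CC[C@@H](O)[C@H]23)cc1
F11 | step 16 | 6ξ-(4-methoxybenzyloxy)-11,12,13-trinordauc-8-en-4-one | COc1ccc(COC2CC(C)=CC[C@@]3(C)CCC(=O)[C@H]23)cc1
F12 | step 16 | 6ξ-(4-methoxybenzyloxy)dauc-8-en-4β-ol | COc1ccc(COC2CC(C)=CC[C@@]3(C)CC[C@@](O)(C(C)C)[C@H]23)cc1
F13 | step 16 | dauc-8-ene-4β,6ξ-diol | OC1CC(C)=CC[C@@]2(C)CC[C@@](O)(C(C)C)[C@H]12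
F14 | step 18 | 4β-hydroxydauc-8-en-6α-yl 3,4-dimethoxybenzoate | COc1ccc(C(=O)O[C@H]2CC(C)=CC[C@@]3(C)CC[C@@](O)(C(C)C)[C@H]23)cc1OC
A1 | alternative 1 | methylaluminium bis(4-bromo-2,6-di-tert-butylphenoxide) | C[Al](Oc1c(cc(Br)cc1C(C)(C)C)C(C)(C)C)Oc1c(cc(Br)cc1C(C)(C)C)C(C)(C)C
A2 | alternative 1 | 2-allyl-5-isopropyl-2-methyl-5-(tert-butyldimethylsilyloxy)cyclopentane-1-carbaldehyde (ring A with the C6 aldehyde) | C=CC[C@@]1(C)CC[C@@](O[Si](C)(C)C(C)(C)C)(C(C)C)[C@@H]1C=O
A3 | alternative 2 | 3-(3-methylbut-3-en-1-yl)cyclopent-2-en-1-one | CC(=C)CCC1=CC(=O)CC1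
A4 | alternative 2 | trimethylaluminium | C[Al](C)C
A5 | alternative 2 | copper bis(trifluoromethanesulfonate) | [Cu+2].[O-]S(=O)(=O)C(F)(F)F.[O-]S(=O)(=O)C(F)(F)F
A6 | alternative 2 | acrolein | C=CC=O
A7 | alternative 2 | 2-(1-hydroxyallyl)-3-methyl-3-(3-methylbut-3-enyl)cyclopentanone | O[C@@H](C=C)[C@H]1C(=O)CC[C@]1(C)CCC(C)=C
A8 | alternative 3 | methyl 2-[(5S)-5-(tert-butyldimethylsilyloxy)-2-methylcyclopent-1-en-1-yl]-2-diazoacetate | COC(=O)C(=[N+]=[N-])C1=C(C)CC[C@@H]1O[Si](C)(C)C(C)(C)C
A9 | alternative 3 | isoprene | C=CC(C)=C
A10 | alternative 3 | dirhodium tetrakis[1-(4-dodecylphenylsulfonyl)pyrrolidine-2-carboxylate] (one enantiomer; the SMILES omits its configuration) | [Rh+2].[Rh+2].CCCCCCCCCCCCc1ccc(cc1)S(=O)(=O)N1CCCC1C([O-])=O.CCCCCCCCCCCCc1ccc(cc1)S(=O)(=O)N1CCCC1C([O-])=O.CCCCCCCCCCCCc1ccc(cc1)S(=O)(=O)N1CCCC1C([O-])=O.CCCCCCCCCCCCc1ccc(cc1)S(=O)(=O)N1CCCC1C([O-])=O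
A11 | alternative 3 | methyl (3S,8aR)-3-(tert-butyldimethylsilyloxy)-6,8a-dimethyl-1,2,3,5,8,8a-hexahydroazulene-4-carboxylate | COC(=O)C1=C2[C@@H](O[Si](C)(C)C(C)(C)C)CC[C@]2(C)CC=C(C)C1
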